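## Plan

1. Ring letters follow the SMILES. A is the terminal 3,5-dihydroxyphenyl ring, and B, C and D form the ether-linked chain. E–F and G–H are the two biaryl arms on D, and I–J is the biaryl arm on B. All 24 hydroxyls travel as methyl ethers until the last step.
2. Enabling feature: in ring D, the carbon bonded to the oxygen leading to ring C lies between two carbons that bear the same biaryloxy group (O–E and O–G), and the carbon para to it bears OH. This is the substitution map of 2,6-difluoro-4-methoxybenzaldehyde, with the formyl carbon read as a placeholder for oxygen. Ring B repeats the map with two unlike aryloxy groups.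
3. Cuts: the six diaryl ether links, each broken at the carbon of the ring that can be made electrophilic (D carbon–O of E, D carbon–O of G, C carbon–O of D, B carbon–O of C, B carbon–O of I, A carbon–O of B). The three identical biaryl C–C bonds (E–F, G–H, I–J) are also cut and lead back to 1,3,5-trimethoxybenzene.
4. Forward order: biaryl phenol E–F; both arms onto D; CHO to OH. Ring C then comes from 2,4,6-trifluorobenzaldehyde (para fluoride to the ring D oxygen, ortho fluorides to methoxide), followed by CHO to OH. Ring B arrives as a fluoroaldehyde already carrying I–J, again followed by CHO to OH. Ring A is added by copper-catalysed arylation, and global demethylation ends the route.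
5. Stereochemistry: none has to be set. There is no stereocentre, and each biaryl axis carries one ring (F, H, J) that is symmetric about the axis.

Key step: step 4

Abbreviation in names: Ar = 2,2',4,4',6,6'-hexamethoxybiphenyl-3-yl, attached through the ring carbon that lies between two methoxy groups.

Assumption: 1,3,5-trimethoxybenzene, 2,6-difluoro-4-methoxybenzaldehyde, 2,4,6-trifluorobenzaldehyde and 1-iodo-3,5-dimethoxybenzene are taken as catalogue compounds, and all phenoxide chemistry is run under argon in degassed solvent because 2,4,6-trioxygenated phenols are air-sensitive in base.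

## Route

Step 1
Reactants: 1 1,3,5-trimethoxybenzene (two molecules)
Product: 2 2,2',4,4',6,6'-hexamethoxybiphenyl
Conditions: FeCl3 (1.1 equiv per arene), CH2Cl2, 0 °C to rt; MeOH quench
Reagents that add atoms: none
Why: Oxidative dehydrodimerisation of an electron-rich arene (Scholl-type coupling), in which FeCl3 takes one electron from 1, the radical cation is attacked by a second molecule of 1 and two protons are lost, while the twisted tetra-ortho-substituted product should couple further only slowly.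

Step 2
Reactants: 2 2,2',4,4',6,6'-hexamethoxybiphenyl
Product: 5 2,2',4,4',6,6'-hexamethoxybiphenyl-3-ol, via aryllithium 3 (not isolated), via dimethyl arylboronate 4 (not isolated)
Conditions: n-BuLi (0.9 equiv), TMEDA, THF, 0 °C; B(OMe)3, −78 °C to rt; 30% H2O2, AcOH, 0 °C to rt
Reagents that add atoms: hydrogen peroxide, OO (the oxygen of 5); n-butyllithium, [Li]CCCC (the lithium of 3); trimethyl borate, COB(OC)OC (boron and two methoxy groups of 4)
Why: Directed ortho-metalation, borylation and peroxide oxidation with 1,2-aryl shift; all four ring hydrogens of 2 are equivalent and each lies between two methoxy groups, so the only issue is single against double lithiation, which a slight deficit of base should hold down, with neutral 2 recovered and the more polar diol removed by chromatography.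

Step 3
Reactants: 5 2,2',4,4',6,6'-hexamethoxybiphenyl-3-ol; 6 2,6-difluoro-4-methoxybenzaldehyde (3 equiv)
Product: 7 2-fluoro-4-methoxy-6-(ArO)benzaldehyde (ring B precursor carrying arm I–J)
Conditions: K2CO3, DMF, 60 °C, Ar
Reagents that add atoms: none
Why: Nucleophilic aromatic substitution (addition–elimination) ortho to a formyl group; the remaining fluoride of 7 is less reactive than those of 6 because the new aryloxy group is a donor, so an excess of 6 and a moderate temperature should stop the reaction at single displacement.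

Step 4
Reactants: 5 2,2',4,4',6,6'-hexamethoxybiphenyl-3-ol (2.5 equiv, two molecules incorporated); 6 2,6-difluoro-4-methoxybenzaldehyde
Product: 8 4-methoxy-2,6-bis(ArO)benzaldehyde, via monofluoride 7 (not isolated)
Conditions: Cs2CO3 (3 equiv), DMSO, 110 °C, Ar
Reagents that add atoms: none
Why: This is a twofold addition–elimination in which the cesium phenoxide of 5 adds to a C–F carbon of 6, the charge of the Meisenheimer adduct is spread onto the ortho formyl oxygen and fluoride leaves, after which the same events repeat on monofluoride 7. The closest known reaction type is the displacement of fluoride from 2-fluoro- and 2,6-difluorobenzaldehydes by phenoxides with carbonate bases in dipolar aprotic solvents. No ring closes and no stereocentre forms, the two new bonds being the aryl C–O bonds at the ring D carbons on either side of the formyl carbon. The only selectivity required is completeness, since the two fluorides of 6 are equivalent and the methoxy group para to the formyl group is a far poorer leaving group than fluoride; the donor effect of the first aryloxy group slows the second displacement, which is answered by the excess of 5 and by heating. Each electrophilic carbon has only a hydrogen-bearing carbon and the flat formyl group as neighbours, so a phenoxide with two ortho methoxy groups can still reach it, and any exchange of aryloxy groups at the activated positions is degenerate because both arms are alike. Exclusion of air should protect the electron-rich phenoxide, and dry carbonate leaves the non-enolisable aldehyde untouched.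

Step 5
Reactants: 8 4-methoxy-2,6-bis(ArO)benzaldehyde
Product: 10 4-methoxy-2,6-bis(ArO)phenol, via ring D aryl formate 9 (not isolated)
Conditions: mCPBA (1.3 equiv), CH2Cl2, 0 °C to rt; aq Na2SO3 wash; cat. K2CO3, MeOH–THF, 0 °C, Ar
Reagents that add atoms: 3-chloroperoxybenzoic acid (mCPBA), O=C(OO)c1cccc(Cl)c1
Why: Baeyer–Villiger oxidation of an electron-rich benzaldehyde followed by methanolysis of the aryl formate (Dakin-type exchange of CHO for OH); the ring with three oxygen donors ortho and para to the carbonyl migrates in preference to hydrogen, and the ether and biaryl bonds should be left alone by the peracid at low temperature.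

Step 6
Reactants: 10 4-methoxy-2,6-bis(ArO)phenol; 11 2,4,6-trifluorobenzaldehyde (1.5 equiv)
Product: 12 2,6-difluoro-4-[4-methoxy-2,6-bis(ArO)phenoxy]benzaldehyde
Conditions: Cs2CO3, DMF, 0 °C to rt, Ar
Reagents that add atoms: none
Why: Nucleophilic aromatic substitution on a polyfluorobenzaldehyde; all three fluorides are activated, but the phenoxide of 10 is flanked by two large aryloxy groups and should take the para carbon, whose neighbours both carry hydrogen, rather than an ortho carbon beside the formyl group, while the excess of 11 suppresses a second arylation.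

Step 7
Reactants: 12 2,6-difluoro-4-[4-methoxy-2,6-bis(ArO)phenoxy]benzaldehyde
Product: 14 2,6-dimethoxy-4-[4-methoxy-2,6-bis(ArO)phenoxy]benzaldehyde, via fluoro methoxy aldehyde 13 (not isolated)
Conditions: NaOMe (3 equiv), MeOH–THF, 50 °C
Reagents that add atoms: sodium methoxide, [Na+].[O-]C
Why: Nucleophilic aromatic substitution by methoxide at the two carbons ortho to the formyl group, a standard conversion of 2,6-difluorobenzaldehydes; fluoride is displaced much faster than the para aryloxy group, so the ring C–O–ring D link should persist.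

Step 8
Reactants: 14 2,6-dimethoxy-4-[4-methoxy-2,6-bis(ArO)phenoxy]benzaldehyde
Product: 16 2,6-dimethoxy-4-[4-methoxy-2,6-bis(ArO)phenoxy]phenol, via ring C aryl formate 15 (not isolated)
Conditions: mCPBA (1.3 equiv), CH2Cl2, 0 °C to rt; aq Na2SO3 wash; cat. K2CO3, MeOH–THF, 0 °C, Ar
Reagents that add atoms: 3-chloroperoxybenzoic acid (mCPBA), O=C(OO)c1cccc(Cl)c1
Why: Baeyer–Villiger/Dakin-type exchange as in step 5, here on a 2,4,6-trioxygenated benzaldehyde of the 2,4,6-trimethoxybenzaldehyde type, for which aryl migration is the normal course.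

Step 9
Reactants: 16 2,6-dimethoxy-4-[4-methoxy-2,6-bis(ArO)phenoxy]phenol; 7 2-fluoro-4-methoxy-6-(ArO)benzaldehyde (1.5 equiv)
Product: 17 2-(ArO)-4-methoxy-6-{2,6-dimethoxy-4-[4-methoxy-2,6-bis(ArO)phenoxy]phenoxy}benzaldehyde
Conditions: Cs2CO3, DMSO, 110 °C, Ar
Reagents that add atoms: none
Why: The same addition–elimination as the second half of step 4; the phenoxide of 16 has the 2,6-dimethoxy environment of 5, and keeping electrophile 7 in excess should leave little free phenoxide to exchange the aryloxy groups that sit ortho to the formyl group.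

Step 10
Reactants: 17 2-(ArO)-4-methoxy-6-{2,6-dimethoxy-4-[4-methoxy-2,6-bis(ArO)phenoxy]phenoxy}benzaldehyde
Product: 19 2-(ArO)-4-methoxy-6-{2,6-dimethoxy-4-[4-methoxy-2,6-bis(ArO)phenoxy]phenoxy}phenol, via ring B aryl formate 18 (not isolated)
Conditions: mCPBA (1.3 equiv), CH2Cl2, 0 °C to rt; aq Na2SO3 wash; cat. K2CO3, MeOH–THF, 0 °C, Ar
Reagents that add atoms: 3-chloroperoxybenzoic acid (mCPBA), O=C(OO)c1cccc(Cl)c1
Why: Baeyer–Villiger/Dakin-type exchange on an aldehyde with the same 2,6-diaryloxy-4-methoxy pattern as 8, so the behaviour seen in step 5 should carry over.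

Step 11
Reactants: 19 2-(ArO)-4-methoxy-6-{2,6-dimethoxy-4-[4-methoxy-2,6-bis(ArO)phenoxy]phenoxy}phenol; 20 1-iodo-3,5-dimethoxybenzene (2 equiv)
Product: 21 tetracosa-O-methyl ether of the target: 2-(3,5-dimethoxyphenoxy)-1-(ArO)-5-methoxy-3-{2,6-dimethoxy-4-[4-methoxy-2,6-bis(ArO)phenoxy]phenoxy}benzene
Conditions: CuI (20 mol %), picolinic acid (40 mol %), K3PO4, DMSO, 90 °C, Ar
Reagents that add atoms: none
Why: Ullmann-type diaryl ether synthesis; the CuI/picolinic acid system tolerates phenols with two ortho substituents, and the aryl iodide is unhindered, with both methoxy groups meta to iodine.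

Step 12
Reactants: 21 tetracosa-O-methyl ether of the target
Product: 22 CNP0294555.0 (target, 24 free hydroxyls)
Conditions: BBr3 (3 equiv per OMe), CH2Cl2, −78 °C to rt; ice–water; Sephadex LH-20 (MeOH), Ar
Reagents that add atoms: none
Why: Lewis acid cleavage of aryl methyl ethers, in which BBr3 binds each methoxy oxygen and bromide removes the methyl group by SN2; the diaryl ether and biaryl bonds are inert because they offer no sp3 carbon, and the boron aryloxides (a mixture, no single compound) are hydrolysed at the quench.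

## Compound list

1 | 1,3,5-trimethoxybenzene | COc1cc(OC)cc(OC)c1 | starting material
2 | 2,2',4,4',6,6'-hexamethoxybiphenyl | COc1cc(OC)c(-c2c(OC)cc(OC)cc2OC)c(OC)c1 | intermediate
3 | (2,2',4,4',6,6'-hexamethoxybiphenyl-3-yl)lithium | [Li]c1c(OC)cc(OC)c(-c2c(OC)cc(OC)cc2OC)c1OC | intermediate
4 | dimethyl (2,2',4,4',6,6'-hexamethoxybiphenyl-3-yl)boronate | COB(OC)c1c(OC)cc(OC)c(-c2c(OC)cc(OC)cc2OC)c1OC | intermediate
5 | 2,2',4,4',6,6'-hexamethoxybiphenyl-3-ol | COc1cc(OC)c(-c2c(OC)cc(OC)cc2OC)c(OC)c1O | intermediate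
6 | 2,6-difluoro-4-methoxybenzaldehyde | COc1cc(F)c(C=O)c(F)c1 | starting material
7 | 2-fluoro-4-methoxy-6-(ArO)benzaldehyde | COc1cc(F)c(C=O)c(Oc2c(OC)cc(OC)c(-c3c(OC)cc(OC)cc3OC)c2OC)c1 | intermediate
8 | 4-methoxy-2,6-bis(ArO)benzaldehyde | COc1cc(Oc2c(OC)cc(OC)c(-c3c(OC)cc(OC)cc3OC)c2OC)c(C=O)c(Oc2c(OC)cc(OC)c(-c3c(OC)cc(OC)cc3OC)c2OC)c1 | intermediate
9 | 4-methoxy-2,6-bis(ArO)phenyl formate | COc1cc(Oc2c(OC)cc(OC)c(-c3c(OC)cc(OC)cc3OC)c2OC)c(OC=O)c(Oc2c(OC)cc(OC)c(-c3c(OC)cc(OC)cc3OC)c2OC)c1 | intermediate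
10 | 4-methoxy-2,6-bis(ArO)phenol (ring D phenol) | COc1cc(Oc2c(OC)cc(OC)c(-c3c(OC)cc(OC)cc3OC)c2OC)c(O)c(Oc2c(OC)cc(OC)c(-c3c(OC)cc(OC)cc3OC)c2OC)c1 | intermediate
11 | 2,4,6-trifluorobenzaldehyde | O=Cc1c(F)cc(F)cc1F | starting material
12 | 2,6-difluoro-4-[4-methoxy-2,6-bis(ArO)phenoxy]benzaldehyde | O=Cc1c(F)cc(Oc2c(Oc3c(OC)cc(OC)c(-c4c(OC)cc(OC)cc4OC)c3OC)cc(OC)cc2Oc2c(OC)cc(OC)c(-c3c(OC)cc(OC)cc3OC)c2OC)cc1F | intermediate
13 | 2-fluoro-6-methoxy-4-[4-methoxy-2,6-bis(ArO)phenoxy]benzaldehyde | O=Cc1c(F)cc(Oc2c(Oc3c(OC)cc(OC)c(-c4c(OC)cc(OC)cc4OC)c3OC)cc(OC)cc2Oc2c(OC)cc(OC)c(-c3c(OC)cc(OC)cc3OC)c2OC)cc1OC | intermediate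
14 | 2,6-dimethoxy-4-[4-methoxy-2,6-bis(ArO)phenoxy]benzaldehyde | O=Cc1c(OC)cc(Oc2c(Oc3c(OC)cc(OC)c(-c4c(OC)cc(OC)cc4OC)c3OC)cc(OC)cc2Oc2c(OC)cc(OC)c(-c3c(OC)cc(OC)cc3OC)c2OC)cc1OC | intermediate
15 | 2,6-dimethoxy-4-[4-methoxy-2,6-bis(ArO)phenoxy]phenyl formate | O=COc1c(OC)cc(Oc2c(Oc3c(OC)cc(OC)c(-c4c(OC)cc(OC)cc4OC)c3OC)cc(OC)cc2Oc2c(OC)cc(OC)c(-c3c(OC)cc(OC)cc3OC)c2OC)cc1OC | intermediate
16 | 2,6-dimethoxy-4-[4-methoxy-2,6-bis(ArO)phenoxy]phenol (ring C phenol) | Oc1c(OC)cc(Oc2c(Oc3c(OC)cc(OC)c(-c4c(OC)cc(OC)cc4OC)c3OC)cc(OC)cc2Oc2c(OC)cc(OC)c(-c3c(OC)cc(OC)cc3OC)c2OC)cc1OC | intermediate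
17 | 2-(ArO)-4-methoxy-6-{2,6-dimethoxy-4-[4-methoxy-2,6-bis(ArO)phenoxy]phenoxy}benzaldehyde | COc1cc(Oc2c(OC)cc(Oc3c(Oc4c(OC)cc(OC)c(-c5c(OC)cc(OC)cc5OC)c4OC)cc(OC)cc3Oc3c(OC)cc(OC)c(-c4c(OC)cc(OC)cc4OC)c3OC)cc2OC)c(C=O)c(Oc2c(OC)cc(OC)c(-c3c(OC)cc(OC)cc3OC)c2OC)c1 | intermediate
18 | 2-(ArO)-4-methoxy-6-{2,6-dimethoxy-4-[4-methoxy-2,6-bis(ArO)phenoxy]phenoxy}phenyl formate | COc1cc(Oc2c(OC)cc(Oc3c(Oc4c(OC)cc(OC)c(-c5c(OC)cc(OC)cc5OC)c4OC)cc(OC)cc3Oc3c(OC)cc(OC)c(-c4c(OC)cc(OC)cc4OC)c3OC)cc2OC)c(OC=O)c(Oc2c(OC)cc(OC)c(-c3c(OC)cc(OC)cc3OC)c2OC)c1 | intermediate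
19 | 2-(ArO)-4-methoxy-6-{2,6-dimethoxy-4-[4-methoxy-2,6-bis(ArO)phenoxy]phenoxy}phenol (ring B phenol) | COc1cc(Oc2c(OC)cc(Oc3c(Oc4c(OC)cc(OC)c(-c5c(OC)cc(OC)cc5OC)c4OC)cc(OC)cc3Oc3c(OC)cc(OC)c(-c4c(OC)cc(OC)cc4OC)c3OC)cc2OC)c(O)c(Oc2c(OC)cc(OC)c(-c3c(OC)cc(OC)cc3OC)c2OC)c1 | intermediate
20 | 1-iodo-3,5-dimethoxybenzene | COc1cc(I)cc(OC)c1 | starting material
21 | tetracosa-O-methyl ether of the target | COc1cc(Oc2c(OC)cc(Oc3c(Oc4c(OC)cc(OC)c(-c5c(OC)cc(OC)cc5OC)c4OC)cc(OC)cc3Oc3c(OC)cc(OC)c(-c4c(OC)cc(OC)cc4OC)c3OC)cc2OC)c(Oc2cc(OC)cc(OC)c2)c(Oc2c(OC)cc(OC)c(-c3c(OC)cc(OC)cc3OC)c2OC)c1 | intermediate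
22 | CNP0294555.0 | Oc1cc(O)cc(Oc2c(Oc3c(O)cc(Oc4c(Oc5c(O)cc(O)c(-c6c(O)cc(O)cc6O)c5O)cc(O)cc4Oc4c(O)cc(O)c(-c5c(O)cc(O)cc5O)c4O)cc3O)cc(O)cc2Oc2c(O)cc(O)c(-c3c(O)cc(O)cc3O)c2O)c1 | target

## Step count and risks

Total step count: 12.
Longest linear sequence: 11 steps (1, 2, 4, 5, 6, 7, 8, 9, 10, 11, 12) from 1,3,5-trimethoxybenzene. Step 3 is a one-step branch from 5 and 6.

**Step 12.** The cleavage of 24 methyl ethers may stop short because partly cleaved boron aryloxides precipitate from CH2Cl2. The free polyphenol may also be lost to air oxidation and irreversible adsorption during purification.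

The fallback sets out from 21 and comes back at 22, and it moves purification to a protected stage. The crude phenol mixture from the BBr3 treatment is not purified. It is peracetylated (Ac2O, pyridine, cat. DMAP, rt) to the tetracosaacetate F1, a neutral, air-stable compound that can be chromatographed on silica. Fractions that still hold methyl groups can then be removed or sent back to BBr3. Acid methanolysis of pure F1 (methanolic HCl, 0 °C to rt, Ar) then releases 22, with only volatile co-products to evaporate.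

**Step 11.** The phenoxide of 19, crowded by two large aryloxy groups, may bind poorly to copper. C–O bond formation would then lose out to reduction of the aryl iodide and slow degradation of the phenol.

The fallback sets out from 19 and comes back at 21, and it replaces metal catalysis by the addition–elimination logic of steps 6 and 7.
- The phenoxide of 19 takes the para fluoride of 11 (Cs2CO3, DMF, 0 °C to rt) to give the ring A difluoroaldehyde F2.
- NaOMe (MeOH–THF, 50 °C) passes through the fluoro methoxy aldehyde F3, which is not isolated, to the ring A dimethoxyaldehyde F4.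
- A Tsuji–Wilkinson decarbonylation ([RhCl(cod)]2, dppp, diglyme, reflux) removes the now superfluous formyl group of F4 as carbon monoxide and gives 21.

**Step 9.** Fluoride displacement may stall, because the electrophile is deactivated by two oxygen donors and both partners are bulky. The long heating then needed may erode the formyl group and allow exchange of the aryloxy group already in place.

The fallback sets out from 5 and 16 and comes back at 17. It uses a nitrile as the activating group, which is rod-shaped, inert to base and stable at higher temperature.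
- Phenol 5 and purchased 2,6-difluoro-4-methoxybenzonitrile (COc1cc(F)c(C#N)c(F)c1, in excess; K2CO3, DMF, 60 °C) give 2-fluoro-4-methoxy-6-(ArO)benzonitrile F5.
- F5 and the phenoxide of 16 (Cs2CO3, DMSO, up to 140 °C) give the ring B nitrile F6.
- i-Bu2AlH (toluene, −78 to 0 °C) adds once to form the N-aluminated aldimine F7, which is hydrolysed with dilute HCl to aldehyde 17.

Further compounds
F1 | step 12 | tetracosaacetate of the target | CC(=O)Oc1cc(Oc2c(OC(C)=O)cc(Oc3c(Oc4c(OC(C)=O)cc(OC(C)=O)c(-c5c(OC(C)=O)cc(OC(C)=O)cc5OC(C)=O)c4OC(C)=O)cc(OC(C)=O)cc3Oc3c(OC(C)=O)cc(OC(C)=O)c(-c4c(OC(C)=O)cc(OC(C)=O)cc4OC(C)=O)c3OC(C)=O)cc2OC(C)=O)c(Oc2cc(OC(C)=O)cc(OC(C)=O)c2)c(Oc2c(OC(C)=O)cc(OC(C)=O)c(-c3c(OC(C)=O)cc(OC(C)=O)cc3OC(C)=O)c2OC(C)=O)c1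
F2 | step 11 | ring B phenol 19 O-arylated with a 3,5-difluoro-4-formylphenyl group | COc1cc(Oc2c(OC)cc(Oc3c(Oc4c(OC)cc(OC)c(-c5c(OC)cc(OC)cc5OC)c4OC)cc(OC)cc3Oc3c(OC)cc(OC)c(-c4c(OC)cc(OC)cc4OC)c3OC)cc2OC)c(Oc2cc(F)c(C=O)c(F)c2)c(Oc2c(OC)cc(OC)c(-c3c(OC)cc(OC)cc3OC)c2OC)c1
F3 | step 11 | ring B phenol 19 O-arylated with a 3-fluoro-4-formyl-5-methoxyphenyl group | COc1cc(Oc2c(OC)cc(Oc3c(Oc4c(OC)cc(OC)c(-c5c(OC)cc(OC)cc5OC)c4OC)cc(OC)cc3Oc3c(OC)cc(OC)c(-c4c(OC)cc(OC)cc4OC)c3OC)cc2OC)c(Oc2cc(F)c(C=O)c(OC)c2)c(Oc2c(OC)cc(OC)c(-c3c(OC)cc(OC)cc3OC)c2OC)c1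
F4 | step 11 | ring B phenol 19 O-arylated with a 4-formyl-3,5-dimethoxyphenyl group | COc1cc(Oc2c(OC)cc(Oc3c(Oc4c(OC)cc(OC)c(-c5c(OC)cc(OC)cc5OC)c4OC)cc(OC)cc3Oc3c(OC)cc(OC)c(-c4c(OC)cc(OC)cc4OC)c3OC)cc2OC)c(Oc2cc(OC)c(C=O)c(OC)c2)c(Oc2c(OC)cc(OC)c(-c3c(OC)cc(OC)cc3OC)c2OC)c1
F5 | step 9 | 2-fluoro-4-methoxy-6-(ArO)benzonitrile | COc1cc(F)c(C#N)c(Oc2c(OC)cc(OC)c(-c3c(OC)cc(OC)cc3OC)c2OC)c1
F6 | step 9 | nitrile analogue of 17 (C≡N in place of CHO on ring B) | COc1cc(Oc2c(OC)cc(Oc3c(Oc4c(OC)cc(OC)c(-c5c(OC)cc(OC)cc5OC)c4OC)cc(OC)cc3Oc3c(OC)cc(OC)c(-c4c(OC)cc(OC)cc4OC)c3OC)cc2OC)c(C#N)c(Oc2c(OC)cc(OC)c(-c3c(OC)cc(OC)cc3OC)c2OC)c1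
F7 | step 9 | (E)-N-(diisobutylaluminio)aldimine of 17 | COc1cc(Oc2c(OC)cc(Oc3c(Oc4c(OC)cc(OC)c(-c5c(OC)cc(OC)cc5OC)c4OC)cc(OC)cc3Oc3c(OC)cc(OC)c(-c4c(OC)cc(OC)cc4OC)c3OC)cc2OC)c(/C=N/[Al](CC(C)C)CC(C)C)c(Oc2c(OC)cc(OC)c(-c3c(OC)cc(OC)cc3OC)c2OC)c1
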